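**Retrosynthetic overview**
1. Cathafuran C ⇐ bis-MOM ether 23 ⇐ chroman-4-one 21; the chromene C3=C4 bond comes from ketone reduction and dehydration.
2. 21 ⇐ Suzuki–Miyaura union of chromanone aryl triflate 12 with benzofuran-2-yl boronate 20 (the aryl–benzofuran bond is the convergence point).
3. 12 ⇐ 5,7-dihydroxy-2,2-dimethylchroman-4-one 3; the chelated 5-OH delivers an allyl group to C6 (Claisen), which is converted to prenyl by cross-metathesis, and the same OH then becomes the triflate. 3 ⇐ phloroglucinol + 3-methylbut-2-enoic acid by acylation and intramolecular oxa-Michael ring closure.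
4. 20 ⇐ 2,4-dihydroxybenzaldehyde + ethyl bromoacetate by O-alkylation and intramolecular aldol condensation, then decarboxylation and C2-borylation.
5. Ring order: the pyranone ring (oxa-Michael) and the furan ring (aldol) are closed in separate branches; both benzene rings are bought.

Assumption: the target has no stereocentre and no configurationally stable axis, so "single enantiomer" is taken to mean the single achiral compound drawn.

**Branch A: chromanone triflate**

Step 1
Reactants: 1 phloroglucinol; 2 3-methylbut-2-enoic acid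
Product: 3, 5,7-dihydroxy-2,2-dimethylchroman-4-one
Conditions: P2O5/MeSO3H (Eaton's reagent), 70 °C, 1 h
Reagents that add atoms: 3-methylbut-2-enoic acid (2), CC(C)=CC(=O)O
Why: Friedel–Crafts acylation gives the 2'-hydroxyaryl 3-methylbut-2-enyl ketone, which closes the pyranone ring in situ by intramolecular oxa-Michael addition; the symmetry of phloroglucinol means only one product is possible.

Step 2
Reactants: 3
Product: 5, 5-hydroxy-7-(methoxymethoxy)-2,2-dimethylchroman-4-one
Conditions: MOMCl (1.1 equiv), i-Pr2NEt, CH2Cl2, 0 °C → rt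
Reagents that add atoms: chloromethyl methyl ether (4), COCCl
Why: Selective O-alkylation: the 5-OH is hydrogen-bonded to the C4 carbonyl and unreactive, so only the more acidic 7-OH is protected.

Step 3
Reactants: 5
Product: 7, 5-(allyloxy)-7-(methoxymethoxy)-2,2-dimethylchroman-4-one
Conditions: allyl bromide, K2CO3, DMF, 60 °C
Reagents that add atoms: allyl bromide (6), C=CCBr
Why: Williamson etherification; the chelated phenol is alkylated under forcing carbonate/DMF conditions now that it is the only free OH.

Step 4
Reactants: 7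
Product: 8, 6-allyl-5-hydroxy-7-(methoxymethoxy)-2,2-dimethylchroman-4-one
Conditions: PhNEt2, 200 °C (sealed tube or microwave), Ar
Reagents that add atoms: none
Why: Aromatic Claisen rearrangement; the only free ortho position of the 5-O-allyl ether is C6 (C4a is blocked), so the allyl group is placed unambiguously and the dienone tautomerises back to the chelated phenol.

Step 5
Reactants: 8
Product: 10, 5-hydroxy-7-(methoxymethoxy)-2,2-dimethyl-6-(3-methylbut-2-en-1-yl)chroman-4-one
Conditions: Grubbs II (5 mol %), 2-methyl-2-butene/CH2Cl2, 40 °C, sealed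
Reagents that add atoms: 2-methyl-2-butene (9), CC=C(C)C
Why: Olefin cross-metathesis of a terminal allyl group with excess 2-methyl-2-butene is the standard allyl-to-prenyl conversion and tolerates the chelated phenol and ketone.

Step 6
Reactants: 10
Product: 12, 7-(methoxymethoxy)-2,2-dimethyl-6-(3-methylbut-2-en-1-yl)-4-oxochroman-5-yl trifluoromethanesulfonate
Conditions: Tf2O, pyridine, CH2Cl2, −20 → 0 °C
Reagents that add atoms: triflic anhydride (11), O=S(=O)(OS(=O)(=O)C(F)(F)F)C(F)(F)F
Why: O-sulfonylation of the phenol under buffered conditions that leave the prenyl alkene and MOM ether intact; the resulting triflate is activated for oxidative addition by the ortho carbonyl.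

**Branch B: benzofuran boronate**

Step 7
Reactants: 13 2,4-dihydroxybenzaldehyde
Product: 14, 2-hydroxy-4-(methoxymethoxy)benzaldehyde
Conditions: MOMCl (1.1 equiv), K2CO3, acetone, 0 °C → rt
Reagents that add atoms: chloromethyl methyl ether (4), COCCl
Why: Selective O-alkylation of the non-chelated 4-OH; the 2-OH is hydrogen-bonded to the aldehyde.

Step 8
Reactants: 14
Product: 16, ethyl 6-(methoxymethoxy)benzofuran-2-carboxylate
Conditions: BrCH2CO2Et, K2CO3, DMF, 90 → 130 °C
Reagents that add atoms: ethyl bromoacetate (15), CCOC(=O)CBr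
Why: O-alkylation followed by intramolecular aldol condensation of the ester enolate onto the ortho aldehyde; dehydration is driven by aromatisation to the benzofuran.

Step 9
Reactants: 16
Product: 17, 6-(methoxymethoxy)benzofuran-2-carboxylic acid
Conditions: LiOH·H2O, THF/MeOH/H2O, rt; citric acid to pH 4
Reagents that add atoms: lithium hydroxide (oxygen of the acid OH), [Li+].[OH-]
Why: Ester saponification; the mild acidification preserves the MOM ether.

Step 10
Reactants: 17
Product: 18, 6-(methoxymethoxy)benzofuran
Conditions: Cu2O (10 mol %), 1,10-phenanthroline, NMP/quinoline, 170–190 °C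
Reagents that add atoms: none
Why: Copper-mediated protodecarboxylation of a heteroaryl-2-carboxylic acid (the classical coumarilic acid → benzofuran reaction) under non-acidic conditions.

Step 11
Reactants: 18
Product: 20, 2-[6-(methoxymethoxy)benzofuran-2-yl]-4,4,5,5-tetramethyl-1,3,2-dioxaborolane
Conditions: n-BuLi, THF, −78 °C, 1 h; then i-PrOBpin, −78 °C → rt
Reagents that add atoms: 2-isopropoxy-4,4,5,5-tetramethyl-1,3,2-dioxaborolane (19), CC(C)OB1OC(C)(C)C(C)(C)O1
Why: Lithiation–borylation; the furan C2–H is the kinetically most acidic position at −78 °C, so it is deprotonated ahead of MOM-directed ortho-lithiation.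

**Union and endgame**

Step 12
Reactants: 12 aryl triflate; 20 boronate (1.5 equiv)
Product: 21, 5-[6-(methoxymethoxy)benzofuran-2-yl]-7-(methoxymethoxy)-2,2-dimethyl-6-(3-methylbut-2-en-1-yl)chroman-4-one
Conditions: XPhos Pd G3 (4 mol %), K3PO4, THF/H2O (10:1), 50 °C
Reagents that add atoms: none (both partners are numbered reactants)
Why: Suzuki–Miyaura coupling; a fast dialkylbiarylphosphine catalyst couples the di-ortho-substituted, carbonyl-activated triflate before the 2-heteroaryl boronate protodeboronates.

Step 13
Reactants: 21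
Product: 22, 5-[6-(methoxymethoxy)benzofuran-2-yl]-7-(methoxymethoxy)-2,2-dimethyl-6-(3-methylbut-2-en-1-yl)chroman-4-ol (racemic at C4)
Conditions: NaBH4, MeOH/THF, 0 °C → rt
Reagents that add atoms: none
Why: Hydride reduction of the aryl ketone; the C4 stereocentre is formed racemic, which is acceptable because it is destroyed in the next step.

Step 14
Reactants: 22
Product: 23, 6-(methoxymethoxy)-2-[7-(methoxymethoxy)-2,2-dimethyl-6-(3-methylbut-2-en-1-yl)-2H-chromen-5-yl]benzofuran
Conditions: MsCl, Et3N, CH2Cl2, 0 °C → rt; then DBU, rt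
Reagents that add atoms: none
Why: Sulfonylation and elimination of the benzylic alcohol (assisted by the para 7-oxygen) give the 2H-chromene without the acid that could cleave MOM or cyclise the prenyl group.

Step 15
Reactants: 23
Product: 24, Cathafuran C, 5-(6-hydroxybenzofuran-2-yl)-2,2-dimethyl-6-(3-methylbut-2-en-1-yl)-2H-chromen-7-ol
Conditions: 3 M aq. HCl, MeOH/THF, 45 °C, monitored closely
Reagents that add atoms: none
Why: Acetal hydrolysis removes both MOM ethers in one step under dilute-acid conditions routinely tolerated by prenylphenols and 2,2-dimethylchromenes.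

**Compound list**
1 | phloroglucinol | Oc1cc(O)cc(O)c1 | starting material
2 | 3-methylbut-2-enoic acid | CC(C)=CC(=O)O | starting material
3 | 5,7-dihydroxy-2,2-dimethylchroman-4-one | CC1(C)CC(=O)c2c(O)cc(O)cc2O1 | intermediate
4 | chloromethyl methyl ether (MOMCl) | COCCl | starting material
5 | 5-hydroxy-7-(methoxymethoxy)-2,2-dimethylchroman-4-one | CC1(C)CC(=O)c2c(O)cc(OCOC)cc2O1 | intermediate
6 | allyl bromide | C=CCBr | starting material
7 | 5-(allyloxy)-7-(methoxymethoxy)-2,2-dimethylchroman-4-one | CC1(C)CC(=O)c2c(OCC=C)cc(OCOC)cc2O1 | intermediate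
8 | 6-allyl-5-hydroxy-7-(methoxymethoxy)-2,2-dimethylchroman-4-one | CC1(C)CC(=O)c2c(O)c(CC=C)c(OCOC)cc2O1 | intermediate
9 | 2-methyl-2-butene | CC=C(C)C | starting material
10 | 5-hydroxy-7-(methoxymethoxy)-2,2-dimethyl-6-(3-methylbut-2-en-1-yl)chroman-4-one | CC1(C)CC(=O)c2c(O)c(CC=C(C)C)c(OCOC)cc2O1 | intermediate
11 | trifluoromethanesulfonic anhydride | O=S(=O)(OS(=O)(=O)C(F)(F)F)C(F)(F)F | starting material
12 | 7-(methoxymethoxy)-2,2-dimethyl-6-(3-methylbut-2-en-1-yl)-4-oxochroman-5-yl triflate | CC1(C)CC(=O)c2c(OS(=O)(=O)C(F)(F)F)c(CC=C(C)C)c(OCOC)cc2O1 | intermediate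
13 | 2,4-dihydroxybenzaldehyde | O=Cc1ccc(O)cc1O | starting material
14 | 2-hydroxy-4-(methoxymethoxy)benzaldehyde | COCOc1ccc(C=O)c(O)c1 | intermediate
15 | ethyl bromoacetate | CCOC(=O)CBr | starting material
16 | ethyl 6-(methoxymethoxy)benzofuran-2-carboxylate | CCOC(=O)c1cc2ccc(OCOC)cc2o1 | intermediate
17 | 6-(methoxymethoxy)benzofuran-2-carboxylic acid | OC(=O)c1cc2ccc(OCOC)cc2o1 | intermediate
18 | 6-(methoxymethoxy)benzofuran | COCOc1ccc2ccoc2c1 | intermediate
19 | 2-isopropoxy-4,4,5,5-tetramethyl-1,3,2-dioxaborolane | CC(C)OB1OC(C)(C)C(C)(C)O1 | starting material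
20 | 2-[6-(methoxymethoxy)benzofuran-2-yl]-4,4,5,5-tetramethyl-1,3,2-dioxaborolane | COCOc1ccc2cc(B3OC(C)(C)C(C)(C)O3)oc2c1 | intermediate
21 | 5-[6-(methoxymethoxy)benzofuran-2-yl]-7-(methoxymethoxy)-2,2-dimethyl-6-(3-methylbut-2-en-1-yl)chroman-4-one | CC1(C)CC(=O)c2c(-c3cc4ccc(OCOC)cc4o3)c(CC=C(C)C)c(OCOC)cc2O1 | intermediate
22 | corresponding chroman-4-ol (racemic) | CC1(C)CC(O)c2c(-c3cc4ccc(OCOC)cc4o3)c(CC=C(C)C)c(OCOC)cc2O1 | intermediate
23 | bis-MOM Cathafuran C | CC1(C)C=Cc2c(-c3cc4ccc(OCOC)cc4o3)c(CC=C(C)C)c(OCOC)cc2O1 | intermediate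
24 | Cathafuran C | CC(C)=CCc1c(O)cc2c(c1-c1cc3ccc(O)cc3o1)C=CC(C)(C)O2 | target

**Totals**
Total steps: 15.
Longest linear sequence: 10 (steps 1–6, then 12–15); the other branch is 9 (steps 7–11, then 12–15).

**Three steps most likely to fail, with fallbacks**
- Step 12 (hindered Suzuki coupling with a protodeboronation-prone 2-benzofuranyl boronate). Fallback: build the furan ring on the hub instead. Convert triflate 12 to the aryl acetylene (Sonogashira with TMS-acetylene, then K2CO3/MeOH) and run a Sonogashira coupling with 5-endo-dig cyclisation against 2-iodo-5-(methoxymethoxy)phenol.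
- Step 4 (Claisen rearrangement at 200 °C; risk of decomposition or retro-oxa-Michael scrambling of the chromanone). Fallback: drop the allyl relay. Iodinate 5 at C6, ortho to the chelated OH (BnNMe3·ICl2, CaCO3), and install the prenyl group by Stille coupling with tributyl(3-methylbut-2-enyl)stannane.
- Step 15 (acidic MOM removal next to an ortho-prenylphenol and a 2H-chromene; risk of chroman formation). Fallback: change the protecting-group plan to SEM ethers (SEMCl in steps 2 and 7) and finish with fluoride (TBAF, DMPU, 60–80 °C), so no acid is used at the end.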